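## Retrosynthetic overview

1. The target comes from its hexa-O-benzyl ether by one global hydrogenolysis; the ester C–O bond is cut to a 2,3-cis-flavan-3-ol and tri-O-benzylgalloyl chloride.
2. The (2R,3R)-flavan-3-ol comes from a racemic flavan-3-one: C2 of the ketone (α to C=O, benzylic, bound to O1) epimerises, so one dynamic kinetic hydrogenation sets C2 and C3 together.
3. The flavan-3-one comes from a racemic aryl propargyl ether: ring C is closed by forming the C4–C4a bond in a gold-catalysed oxidative cyclisation. The terminal alkyne is C3–C4, a pyridine N-oxide supplies the C3 oxygen, and the α-oxo gold carbene at C4 is captured by ring A.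
4. Enabling feature: ring A is a phloroglucinol ring, so the carbon that becomes C4a is ortho to O1, ortho to the C5 oxygen and para to the C7 oxygen, and the two carbons ortho to O1 are equivalent. C3 bears oxygen next to an unsubstituted C4 methylene, which is what Markovnikov oxidation of a terminal alkyne delivers.
5. The ether comes from Mitsunobu union of 3,5-bis(benzyloxy)phenol with the propargylic alcohol made from O-benzylisovanillin and ethynylmagnesium bromide. Rings A and B and the galloyl ring are bought; ring C is the only ring formed.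

Key step: step 3

Assumption: the catalyst enantiomer named in step 4 is taken, by analogy with 2-aryl- and 2-alkoxycycloalkanones, to be the one matched with the (2R)-ketone; if a first run shows the opposite sense, the antipodal complex RuCl2[(R)-xylBINAP][(R)-DAIPEN] is used with no other change.

## Route

Step 1
Reactants: 1 3-(benzyloxy)-4-methoxybenzaldehyde
Product: 2 rac-1-[3-(benzyloxy)-4-methoxyphenyl]prop-2-yn-1-ol
Conditions: HC≡CMgBr (1.3 equiv), THF, 0 °C to rt; then sat. aq. NH4Cl
Reagents that add atoms: ethynylmagnesium bromide, C#C[Mg]Br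
Why: Grignard 1,2-addition of an alkynyl nucleophile to an aromatic aldehyde is fast and tolerates the aryl ethers; the carbinol centre is formed as a racemate on purpose, because this centre becomes configurationally labile in 6 and is set in step 4.

Step 2
Reactants: 2 rac-1-[3-(benzyloxy)-4-methoxyphenyl]prop-2-yn-1-ol; 3 3,5-bis(benzyloxy)phenol
Product: 4 rac-1,3-bis(benzyloxy)-5-({1-[3-(benzyloxy)-4-methoxyphenyl]prop-2-yn-1-yl}oxy)benzene
Conditions: PPh3, DIAD, toluene, 0 °C to rt
Reagents that add atoms: none
Why: Mitsunobu etherification, in which the acidic phenol (pKa about 9–10) protonates the phosphonium betaine and its phenoxide displaces the oxyphosphonium group at the propargylic carbon with O-selectivity; the centre stays racemic, so no stereochemical fidelity is asked of the displacement.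

Step 3
Reactants: 4 rac-1,3-bis(benzyloxy)-5-({1-[3-(benzyloxy)-4-methoxyphenyl]prop-2-yn-1-yl}oxy)benzene
Product: 6 rac-5,7-bis(benzyloxy)-2-[3-(benzyloxy)-4-methoxyphenyl]chroman-3-one, via alpha-oxo gold carbene 5 (not isolated)
Conditions: [(Me4tBuXPhos)Au]NTf2 (5 mol%; Me4tBuXPhos = 2-di-tert-butylphosphino-3,4,5,6-tetramethyl-2',4',6'-triisopropylbiphenyl), 2,6-dichloropyridine N-oxide (1.5 equiv), ClCH2CH2Cl, rt
Reagents that add atoms: 2,6-dichloropyridine N-oxide, [O-][n+]1c(Cl)cccc1Cl
Why: The cationic monovalent gold catalyst π-activates the terminal alkyne of 4, the N-oxide oxygen adds to the internal alkyne carbon (Markovnikov, future C3) and N–O cleavage expels 2,6-dichloropyridine to give the α-oxo gold carbene 5, whose electrophilic carbene carbon (future C4) is attacked by the ortho carbon of ring A (future C4a); rearomatisation and protodeauration then release ketone 6. The closest known reaction type is the gold-catalysed oxidative cyclisation of aryl propargyl ethers to chroman-3-ones with pyridine N-oxides, a diazo-free counterpart of the rhodium carbenoid cyclisation of aryloxy diazoketones. Ring C closes in a 6-exo-trig mode at the carbene carbon (Friedel–Crafts-type C–H functionalisation through a Wheland intermediate). No stereocentre is created: C3 becomes a carbonyl carbon, and C2 is carried as a racemate on purpose because in 6 it is α to the ketone and is resolved dynamically in step 4. The step needs N-oxide attack to outrun direct 6-endo-dig hydroarylation (bulky biaryl phosphine ligand, excess oxidant), capture by ring A and not ring B (ring A carries three oxygen donors and closes a six-membered ring, whereas ring B would close a five-membered one), and a single regiochemistry on ring A (the two ortho carbons of the 3,5-bis(benzyloxy)phenoxy group are equivalent). The non-basic pyridine by-product leaves the catalyst active without added acid, which protects the acid-labile benzylic ether at C2.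

Step 4
Reactants: 6 rac-5,7-bis(benzyloxy)-2-[3-(benzyloxy)-4-methoxyphenyl]chroman-3-one
Product: 7 (2R,3R)-5,7-bis(benzyloxy)-2-[3-(benzyloxy)-4-methoxyphenyl]chroman-3-ol
Conditions: RuCl2[(S)-xylBINAP][(S)-DAIPEN] (1 mol%), KOtBu (10 mol%), H2 (10 atm), i-PrOH/toluene, 25 °C
Reagents that add atoms: none
Why: Noyori-type bifunctional ketone hydrogenation run as a dynamic kinetic resolution, the reaction type established for 2-aryl- and 2-alkoxycycloalkanones: C2–H of 6 is α to the carbonyl, benzylic and O-substituted, so the enantiomers should interconvert through the enolate faster than they are reduced, the chiral ruthenium hydride selects the (2R)-ketone (C2 set by catalyst control through the resolution) and delivers hydride to C3 anti to the pseudoequatorial C2 aryl group (C3 set cis to it, substrate and catalyst acting in the same sense).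

Step 5
Reactants: 7 (2R,3R)-5,7-bis(benzyloxy)-2-[3-(benzyloxy)-4-methoxyphenyl]chroman-3-ol; 8 3,4,5-tris(benzyloxy)benzoyl chloride
Product: 9 (2R,3R)-5,7-bis(benzyloxy)-2-[3-(benzyloxy)-4-methoxyphenyl]chroman-3-yl 3,4,5-tris(benzyloxy)benzoate
Conditions: Et3N, DMAP (cat.), CH2Cl2, 0 °C to rt
Reagents that add atoms: none
Why: DMAP-catalysed acylation (nucleophilic catalysis through the N-acylpyridinium ion) of the axial secondary alcohol with an acid chloride, the usual way to gallate 2,3-cis-flavan-3-ols; no bond to C2 or C3 is broken, so both configurations are kept.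

Step 6
Reactants: 9 (2R,3R)-5,7-bis(benzyloxy)-2-[3-(benzyloxy)-4-methoxyphenyl]chroman-3-yl 3,4,5-tris(benzyloxy)benzoate
Product: 10 4'-O-methylepicatechin-3-O-gallate
Conditions: H2 (1 atm), Pd(OH)2/C, THF/MeOH, rt
Reagents that add atoms: none
Why: Catalytic hydrogenolysis of the six benzyl aryl ethers under neutral conditions should leave the methyl ether, the gallate ester and the cyclic secondary C2–O1 ether intact and does not touch C2 or C3; with the 4'-oxygen methylated, no para-quinone methide path exists for C2 epimerisation in the free polyphenol.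

## Compound list

1 | 3-(benzyloxy)-4-methoxybenzaldehyde | COc1ccc(C=O)cc1OCc1ccccc1 | starting material
2 | rac-1-[3-(benzyloxy)-4-methoxyphenyl]prop-2-yn-1-ol (racemate) | C#CC(O)c1ccc(OC)c(OCc2ccccc2)c1 | intermediate
3 | 3,5-bis(benzyloxy)phenol | Oc1cc(OCc2ccccc2)cc(OCc2ccccc2)c1 | starting material
4 | rac-1,3-bis(benzyloxy)-5-({1-[3-(benzyloxy)-4-methoxyphenyl]prop-2-yn-1-yl}oxy)benzene (racemate) | C#CC(Oc1cc(OCc2ccccc2)cc(OCc2ccccc2)c1)c1ccc(OC)c(OCc2ccccc2)c1 | intermediate
5 | α-oxo gold carbene: {3-[3,5-bis(benzyloxy)phenoxy]-3-[3-(benzyloxy)-4-methoxyphenyl]-2-oxopropylidene}(Me4tBuXPhos)gold bis(trifluoromethylsulfonyl)imide (racemate, not isolated) | O=C(C=[Au][P+](C(C)(C)C)(C(C)(C)C)c1c(C)c(C)c(C)c(C)c1-c1c(C(C)C)cc(C(C)C)cc1C(C)C)C(Oc1cc(OCc2ccccc2)cc(OCc2ccccc2)c1)c1ccc(OC)c(OCc2ccccc2)c1.O=S(=O)([N-]S(=O)(=O)C(F)(F)F)C(F)(F)F | intermediate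
6 | rac-5,7-bis(benzyloxy)-2-[3-(benzyloxy)-4-methoxyphenyl]chroman-3-one (racemate) | COc1ccc(C2Oc3cc(OCc4ccccc4)cc(OCc4ccccc4)c3CC2=O)cc1OCc1ccccc1 | intermediate
7 | (2R,3R)-5,7-bis(benzyloxy)-2-[3-(benzyloxy)-4-methoxyphenyl]chroman-3-ol (2,3-cis) | COc1ccc([C@H]2Oc3cc(OCc4ccccc4)cc(OCc4ccccc4)c3C[C@H]2O)cc1OCc1ccccc1 | intermediate
8 | 3,4,5-tris(benzyloxy)benzoyl chloride | O=C(Cl)c1cc(OCc2ccccc2)c(OCc2ccccc2)c(OCc2ccccc2)c1 | starting material
9 | (2R,3R)-5,7-bis(benzyloxy)-2-[3-(benzyloxy)-4-methoxyphenyl]chroman-3-yl 3,4,5-tris(benzyloxy)benzoate | COc1ccc([C@H]2Oc3cc(OCc4ccccc4)cc(OCc4ccccc4)c3C[C@H]2OC(=O)c2cc(OCc3ccccc3)c(OCc3ccccc3)c(OCc3ccccc3)c2)cc1OCc1ccccc1 | intermediate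
10 | 4'-O-methylepicatechin-3-O-gallate, (2R,3R) | COc1ccc([C@H]2Oc3cc(O)cc(O)c3C[C@H]2OC(=O)c2cc(O)c(O)c(O)c2)cc1O | target

## Step count and risks

Total step count: 6. Longest linear sequence: 6 steps (1 → 2 → 4 → 6 → 7 → 9 → 10).

Steps most likely to fail:

**Step 4 (dynamic kinetic hydrogenation).** The catalyst may discriminate poorly between the two ketone enantiomers (the carbonyl carbon carries no aryl group), or reduction may outpace C2 epimerisation, so that enantiomeric purity or cis selectivity is eroded; the enolate may also be lost to aerial oxidation. The fallback takes diastereocontrol from the substrate and enantiopurity from a classical resolution. It sets out from 6: LiBH(s-Bu)3 in THF at −78 °C, a reagent known to deliver hydride anti to the C2 aryl group of 2-arylchroman-3-ones, should give the racemic 2,3-cis-flavan-3-ol F1. Acylation with (1S,4R)-camphanic chloride (Et3N, DMAP, CH2Cl2) should give the (2R,3R)-camphanate F2 and the (2S,3S)-camphanate F3, to be separated by crystallisation or chromatography. Cleavage of F2 with LiOH in THF/MeOH/H2O rejoins the route at 7.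

**Step 3 (gold-catalysed oxidative cyclisation).** Ring A may add directly to the gold-activated alkyne before the N-oxide does (hydroarylation), the carbene may be oxidised a second time by the N-oxide, or the Lewis acid may ionise the benzylic C2–O bond. The fallback separates ring closure from oxygenation while forming the same C4–C4a bond. It sets out from 4: [(Ph3P)Au]NTf2 in CH2Cl2 at rt without oxidant should effect the known 6-endo-dig hydroarylation to the racemic 5,7-bis(benzyloxy)-2-[3-(benzyloxy)-4-methoxyphenyl]-2H-chromene F4. Hydroboration–oxidation (BH3·THF; then NaOH, H2O2), with boron adding to C3 anti to the C2 aryl group, should give the racemic 2,3-trans-flavan-3-ol F5. Oxidation with Dess–Martin periodinane rejoins the route at 6.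

**Step 2 (Mitsunobu etherification).** The oxyphosphonium ion at the p-alkoxybenzylic, propargylic carbon may ionise before the phenoxide arrives, with capture at the alkyne terminus (allenyl ether) or at a ring A carbon. The fallback replaces the redox condensation by a two-stage Williamson etherification with a stoichiometric free phenoxide in a dipolar aprotic solvent. It sets out from 2: MsCl and Et3N in CH2Cl2 at −40 °C should give 1-[3-(benzyloxy)-4-methoxyphenyl]prop-2-yn-1-yl methanesulfonate F6, which is used cold and added to the caesium phenoxide of 3 (Cs2CO3, DMF, −20 °C to rt); this rejoins the route at 4.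

## Further compounds

F1 | step 4 | rac-(2R,3R)-5,7-bis(benzyloxy)-2-[3-(benzyloxy)-4-methoxyphenyl]chroman-3-ol (racemic 2,3-cis, both enantiomers written) | COc1ccc([C@H]2Oc3cc(OCc4ccccc4)cc(OCc4ccccc4)c3C[C@H]2O)cc1OCc1ccccc1.COc1ccc([C@@H]2Oc3cc(OCc4ccccc4)cc(OCc4ccccc4)c3C[C@@H]2O)cc1OCc1ccccc1
F2 | step 4 | (2R,3R)-5,7-bis(benzyloxy)-2-[3-(benzyloxy)-4-methoxyphenyl]chroman-3-yl (1S,4R)-camphanate | COc1ccc([C@H]2Oc3cc(OCc4ccccc4)cc(OCc4ccccc4)c3C[C@H]2OC(=O)[C@@]23CC[C@@](C)(C(=O)O2)C3(C)C)cc1OCc1ccccc1
F3 | step 4 | (2S,3S)-5,7-bis(benzyloxy)-2-[3-(benzyloxy)-4-methoxyphenyl]chroman-3-yl (1S,4R)-camphanate | COc1ccc([C@@H]2Oc3cc(OCc4ccccc4)cc(OCc4ccccc4)c3C[C@@H]2OC(=O)[C@@]23CC[C@@](C)(C(=O)O2)C3(C)C)cc1OCc1ccccc1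
F4 | step 3 | rac-5,7-bis(benzyloxy)-2-[3-(benzyloxy)-4-methoxyphenyl]-2H-chromene (racemate) | COc1ccc(C2Oc3cc(OCc4ccccc4)cc(OCc4ccccc4)c3C=C2)cc1OCc1ccccc1
F5 | step 3 | rac-(2R,3S)-5,7-bis(benzyloxy)-2-[3-(benzyloxy)-4-methoxyphenyl]chroman-3-ol (racemic 2,3-trans, both enantiomers written) | COc1ccc([C@H]2Oc3cc(OCc4ccccc4)cc(OCc4ccccc4)c3C[C@@H]2O)cc1OCc1ccccc1.COc1ccc([C@@H]2Oc3cc(OCc4ccccc4)cc(OCc4ccccc4)c3C[C@H]2O)cc1OCc1ccccc1
F6 | step 2 | rac-1-[3-(benzyloxy)-4-methoxyphenyl]prop-2-yn-1-yl methanesulfonate (racemate) | C#CC(OS(C)(=O)=O)c1ccc(OC)c(OCc2ccccc2)c1
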